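In a one-step world the fraction of free monomer left shrinks by the same share in each equal interval, down towards zero. This flask, followed so far up to 90.0 min, leaves that line.

the same everywhere: free monomer 0.050 M; initiator 4.5 mol%

| run | remark | time |
|---|---|---|
| elm | the very flask that is asked about, followed so far |  |
| flask |  | 3.0 h |

elm run (percent of the free monomer charged)

| time / min | monomer in chains / % | free monomer / % |
|---|---|---|
| 6.00 | 2.8 | 96.2 |
| 20.0 | 9.9 | 89.9 |
| 30.0 | 14.5 | 86.5 |
| 50.0 | 19.3 | 80.4 |
| 60.0 | 22.7 | 78.2 |
| 90.0 | 26.7 | 73.6 |

(readings scatter by 0.5 percentage points)

- average number of monomer units in a chain (chains begun, living or dead) at 3.0 h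
- part of the free monomer that has reacted at 3.0 h

- the average divides the monomer in chains by the number of chains begun, living and dead together
- the earlier runs do not show the number of chains; that part of a forecast is a guess

1. First instants. At 6.00 min the flask holds 96.2% free monomer and 2.8% monomer in chains. The two columns add to about the charge, so what leaves the free form is found in chains.

2. Middle. From 30.0 min to 60.0 min the fraction left falls by 8.3 percentage points, but over the next equal interval, to 90.0 min, it falls by 4.6 points. Each drop is thus 0.554 of the one before, as read through the scatter.

3. End. Drops shrinking by a constant ratio have a finite sum, so if that ratio holds, the readings of this flask put the fraction left near 67.9%, not zero. That is a concentration of 0.0339 M: a reading of the floor of free monomer, the c(free monomer) at which its fall stops, or in the usual term the equilibrium monomer concentration.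

4. Reckoning. My own reckoning, with the same ratio over the intervals still to come up to 3.0 h, puts c near 31.1%. The readings show no chain count, so dp stays open here.

5. Forecast. The forecast gives c = 33%, higher than this reckoning, and dp = 8, for which its ground is: “If every initiator starts one chain”.

6. Result. The flask gives dp = 13.4 and c = 32.3%.

    monomer in chains + living end → free monomer + living end, rate k1*[living end] as long as [monomer in chains] is above zero (k = 0.00760 s⁻¹)
    free monomer + living end → monomer in chains + living end, rate k2*[living end]*[free monomer] (k = 0.230 L mol⁻¹ s⁻¹)
    initiator → spent initiator A (k = 0.00140 s⁻¹)
    free monomer + initiator → living end + monomer in chains (k = 0.0600 L mol⁻¹ s⁻¹)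
    2 initiator → spent initiator B (k = 0.550 L mol⁻¹ s⁻¹)

At 3.00 h the living end in this flask stands at 0.00121 M, about half of the initiator charged, with initiator at 0% of its charge. The charge less the floor is 0.0161 M; spread over that living end, it gives 13.3 units per chain.

7. Second flask. With 0.20 M of free monomer at the same loading, the same floor reckons to a fraction left of 16.9%, so c near 83.0%. That neighbour flask gives c = 83.5% at 3.0 h.

The data are calculated for substances that don't exist; scatter was added.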